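(The earlier runs and the new flask are calculated for an exercise; noise was put on by code.)

In a one-step world, X goes to J and the balance of X, the one reagent charged, reads d[X]/dt = −k[X]. I divided that balance by the charge and the charge dropped out, so a first-order step gives J in percent of X charged on one curve. A step of higher order keeps the charge in the balance. The test was therefore elm against cedar, at ten times the charge.

| flask | X | remark | time |
|---|---|---|---|
| cedar | 0.21 M | run made earlier |  |
| elm | 2.1 M | run made earlier |  |
| north | 0.15 M |  | 2.5 h |
| south-west | 0.50 M |  | 2.5 h |
| north-west | 1.5 M |  | 2.5 h |

| run | time / min | J / % |
|---|---|---|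
| cedar | 25.0 | 20 |
| cedar | 50.0 | 29 |
| cedar | 80.0 | 35 |
| cedar | 120 | 42 |
| elm | 25.0 | 15 |
| elm | 50.0 | 29 |
| elm | 80.0 | 36 |
| elm | 120 | 50 |

(readings scatter by 2 percentage points)

- amount of J at the end, in percent of the X charged for north, south-west, north-west, in this order
- the shape of the row from first to last (hardly changes / rises, then falls / falls all the way / rises all the way / falls, then rises)

- "hardly changes" means that all values lie within two and a half points (for a concentration: within two and a half percent of the largest)

I carried one quantity, the charge gap: the mean of elm minus cedar in J at equal times. It came to 1 percentage point. Elm lay 5 points below cedar at 25.0 min and 8 points above it at 120 min, so the split changed sign. The scatter put a standard error of 1.4 points on the mean, and the gap was smaller than that error. I read the order in X as one and expected a flat row.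

For its height I took the mean of the two runs. With the main step by itself, the 46.0% at 120 min gave a constant of 0.00513 min⁻¹, and so 53.7% at 2.5 h. Then I added a back step, which I did not fit but read from the fall of the apparent constant. The apparent constant had fallen from 0.00769 min⁻¹ at 25.0 min, and running that fall on in a straight line gave 47.7%, lower than the one-step figure. A first-order back step keeps the charge out of the balance, and so do further first-order steps. I committed to a flat row near 50.7%.

The forecast gave 45%, 50% and 56%, with the shape rises all the way, on the reading that “high X protects against it”. We parted on the split at 120 min: the forecast built its rise on it, calling its mechanism a guess, and I averaged it with the other readings.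

The flask gave 50.4%, 50.4% and 50.4%, with the shape hardly changes.

    X ⇌ J (K = 23.0, k = 0.0100 min⁻¹)
    Q ⇌ X (k = 7.60 × 10⁻⁴ min⁻¹)
    J ⇌ Q (K = 0.150, k = 0.0130 min⁻¹)
    X ⇌ Z (K = 1.30, k = 0.0180 min⁻¹)

At 2.50 h, north held X at 15.0% of its charge and north-west at 15.0% of its own. I put the charge gap to use once more, on north-west against north. The earlier runs had given 1 point, with an error of 1.4 points. The mean of north-west minus north in J over 1.25 h, 2.50 h and 25.0 h came to 0 points.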